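**Retrosynthetic overview**
1. The butenolide ring is not built. It is bought as 4-bromofuran-2(5H)-one and attached last by Suzuki coupling to a (1E,3E)-dienylboronate.
2. The trisubstituted allylic alcohol/diene comes from an E-selective Horner–Wadsworth–Emmons reaction of an α-alkylated phosphonoacetate with 3-boronoacrolein pinacolate, then ester → CH2OH.
3. The phosphonate comes from C-alkylation of triethyl phosphonoacetate with a bicyclic homoallylic bromide.
4. Rings A and B of the decalin are closed together from an acyclic (3E,7Z)-homofarnesyl bromide by a catalyst-controlled, proton-initiated cation–olefin bicyclization. The 7Z alkene becomes the cis ring fusion and the termination gives the tetrasubstituted ring alkene.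
5. The acyclic triene comes from nerylacetone by cyclopropyl Grignard addition and Julia–Johnson opening. Ring order: A + B in one step, butenolide attached at the end.

Assumption: the target is made exactly as drawn, i.e. a cis-fused decalin (4aR,8aS; 8a-CH3 and 4a-H on the same face) with a (1E,3E)-diene, and nerylacetone is bought as the pure Z isomer.

**Step 1**
Reactants: 1 nerylacetone [(5Z)-6,10-dimethylundeca-5,9-dien-2-one]; 2 cyclopropylmagnesium bromide
Product: 3 (5Z)-2-cyclopropyl-6,10-dimethylundeca-5,9-dien-2-ol (racemic)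
Conditions: 2 (1.3 equiv), THF, 0 °C → rt; then H2O
Reagents that add atoms: none
Why: Grignard 1,2-addition to the methyl ketone; the new carbinol centre is racemic and is destroyed in step 2.

**Step 2**
Reactants: 3 (5Z)-2-cyclopropyl-6,10-dimethylundeca-5,9-dien-2-ol
Product: 4 (3E,7Z)-1-bromo-4,8,12-trimethyltrideca-3,7,11-triene (3E:3Z about 4:1, used as such or enriched on AgNO3–silica)
Conditions: MgBr2·OEt2 (3 equiv), Et2O, reflux
Reagents that add atoms: magnesium bromide, [Mg+2].[Br-].[Br-]
Why: Julia–Johnson cyclopropylcarbinyl → homoallyl rearrangement (ionisation to the tertiary cyclopropylcarbinyl cation, bromide opens the ring) gives mainly the 3E alkene under conditions too mild to touch the 7Z alkene; the C3 geometry carries no stereochemical information into the target because that carbon becomes sp2 in step 3.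

**Step 3**
Reactants: 4 (3E,7Z)-1-bromo-4,8,12-trimethyltrideca-3,7,11-triene
Product: 5 (4aR,8aS)-1-(2-bromoethyl)-2,5,5,8a-tetramethyl-3,4,4a,5,6,7,8,8a-octahydronaphthalene
Conditions: confined chiral imidodiphosphorimidate (IDPi) Brønsted acid (5 mol %, the antipode that gives 4aR,8aS), (CF3)3COH, −20 °C, 72 h; Et3N quench
Reagents that add atoms: none
Why: Proposed new method: the confined chiral acid protonates C-11 of the isopropylidene terminus inside its pocket and the chair–chair folded triene collapses by anti (Stork–Eschenmoser) addition across the 7Z alkene, closing both carbocycles at once (C4a–C5 and C1–C8a bonds) so that 8a-CH3 and 4a-H end up cis with the absolute sense (4aR,8aS) fixed by the catalyst antipode, and the tertiary C-2 cation then loses the adjacent H-1 to the catalyst anion to give the tetrasubstituted, most stable alkene; the closest known reaction type is the catalytic asymmetric proton-initiated polyene bicyclization (IDPi in fluorinated alcohols, chiral Lewis-acid-assisted Brønsted acids) established for hydroxyl-, carboxyl- and aryl-terminated E-polyenes.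

**Step 4**
Reactants: 5 (4aR,8aS)-1-(2-bromoethyl)-2,5,5,8a-tetramethyl-3,4,4a,5,6,7,8,8a-octahydronaphthalene; 6 triethyl phosphonoacetate
Product: 8 ethyl 2-(diethoxyphosphoryl)-4-[(4aR,8aS)-2,5,5,8a-tetramethyl-3,4,4a,5,6,7,8,8a-octahydronaphthalen-1-yl]butanoate (1:1 epimers at C-2), via sodium triethyl phosphonoacetate carbanion 7 (not isolated)
Conditions: 6 (2 equiv), NaH (1.9 equiv), DMF, 0 °C; then 5, NaI (10 mol %), 60 °C
Reagents that add atoms: none
Why: SN2 alkylation of the stabilised phosphonoacetate carbanion by the primary bromide (iodide-assisted, excess nucleophile suppresses dialkylation); the new P-bearing centre forms unselectively and is removed in step 5, and the ring stereocentres are not touched.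

**Step 5**
Reactants: 8 ethyl 2-(diethoxyphosphoryl)-4-[(4aR,8aS)-2,5,5,8a-tetramethyl-3,4,4a,5,6,7,8,8a-octahydronaphthalen-1-yl]butanoate; 9 3-boronoacrolein pinacolate [(E)-3-(4,4,5,5-tetramethyl-1,3,2-dioxaborolan-2-yl)prop-2-enal]
Product: 11 ethyl (2E,4E)-2-{2-[(4aR,8aS)-2,5,5,8a-tetramethyl-3,4,4a,5,6,7,8,8a-octahydronaphthalen-1-yl]ethyl}-5-(4,4,5,5-tetramethyl-1,3,2-dioxaborolan-2-yl)penta-2,4-dienoate, via sodium carbanion of phosphonate 10 (not isolated)
Conditions: NaH (1.05 equiv), THF, 0 °C; then 9 (1.2 equiv), 0 °C → rt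
Reagents that add atoms: none
Why: Horner–Wadsworth–Emmons olefination of an α-alkyl phosphonoacetate gives the (E)-trisubstituted enoate (ester trans to the vinyl chain, i.e. the alkyl chain cis to it, as the target requires), while the E-vinylboronate geometry is carried over unchanged from 9.

**Step 6**
Reactants: 11 ethyl (2E,4E)-2-{2-[(4aR,8aS)-2,5,5,8a-tetramethyl-3,4,4a,5,6,7,8,8a-octahydronaphthalen-1-yl]ethyl}-5-(4,4,5,5-tetramethyl-1,3,2-dioxaborolan-2-yl)penta-2,4-dienoate
Product: 12 (2E,4E)-2-{2-[(4aR,8aS)-2,5,5,8a-tetramethyl-3,4,4a,5,6,7,8,8a-octahydronaphthalen-1-yl]ethyl}-5-(4,4,5,5-tetramethyl-1,3,2-dioxaborolan-2-yl)penta-2,4-dien-1-ol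
Conditions: DIBAL-H (2.5 equiv), CH2Cl2, −78 °C; Rochelle salt work-up
Reagents that add atoms: none
Why: DIBAL-H 1,2-reduction of the conjugated ester to the allylic alcohol at −78 °C, which leaves the pinacol boronate and all alkenes (and their geometry) intact; it is done before the lactone is introduced so that no ester/lactone selectivity is needed.

**Step 7**
Reactants: 12 (2E,4E)-2-{2-[(4aR,8aS)-2,5,5,8a-tetramethyl-3,4,4a,5,6,7,8,8a-octahydronaphthalen-1-yl]ethyl}-5-(4,4,5,5-tetramethyl-1,3,2-dioxaborolan-2-yl)penta-2,4-dien-1-ol; 13 4-bromofuran-2(5H)-one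
Product: 14 4-[(1E,3E)-4-(hydroxymethyl)-6-[(4aR,8aS)-2,5,5,8a-tetramethyl-3,4,4a,5,6,7,8,8a-octahydronaphthalen-1-yl]hexa-1,3-dien-1-yl]furan-2(5H)-one (target)
Conditions: Pd(dppf)Cl2 (5 mol %), K3PO4 (3 equiv), THF/H2O 10:1, 45 °C, degassed, dark
Reagents that add atoms: none
Why: Suzuki–Miyaura sp2–sp2 coupling proceeds with retention of both alkene geometries; the β-bromobutenolide undergoes fast oxidative addition and the free allylic alcohol is tolerated under the mild phosphate base.

**Compound list**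
1 | nerylacetone, (5Z)-6,10-dimethylundeca-5,9-dien-2-one | CC(=O)CC/C=C(/C)CCC=C(C)C | starting material
2 | cyclopropylmagnesium bromide | Br[Mg]C1CC1 | starting material
3 | (5Z)-2-cyclopropyl-6,10-dimethylundeca-5,9-dien-2-ol (racemic) | CC(O)(C1CC1)CC/C=C(/C)CCC=C(C)C | intermediate
4 | (3E,7Z)-1-bromo-4,8,12-trimethyltrideca-3,7,11-triene (major 3E isomer drawn) | BrCC/C=C(\C)CC/C=C(/C)CCC=C(C)C | intermediate
5 | (4aR,8aS)-1-(2-bromoethyl)-2,5,5,8a-tetramethyl-3,4,4a,5,6,7,8,8a-octahydronaphthalene | CC1=C(CCBr)[C@@]2(C)CCCC(C)(C)[C@H]2CC1 | intermediate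
6 | triethyl phosphonoacetate | CCOC(=O)CP(=O)(OCC)OCC | starting material
7 | sodium triethyl phosphonoacetate carbanion | CCOC(=O)[CH-]P(=O)(OCC)OCC.[Na+] | intermediate (not isolated)
8 | ethyl 2-(diethoxyphosphoryl)-4-[(4aR,8aS)-2,5,5,8a-tetramethyl-3,4,4a,5,6,7,8,8a-octahydronaphthalen-1-yl]butanoate (epimers at C-2) | CC1=C(CCC(C(=O)OCC)P(=O)(OCC)OCC)[C@@]2(C)CCCC(C)(C)[C@H]2CC1 | intermediate
9 | 3-boronoacrolein pinacolate, (E)-3-(4,4,5,5-tetramethyl-1,3,2-dioxaborolan-2-yl)prop-2-enal | O=C/C=C/B1OC(C)(C)C(C)(C)O1 | starting material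
10 | sodium carbanion of phosphonate 8 | CC1=C(CC[C-](C(=O)OCC)P(=O)(OCC)OCC)[C@@]2(C)CCCC(C)(C)[C@H]2CC1.[Na+] | intermediate (not isolated)
11 | ethyl (2E,4E)-2-{2-[(4aR,8aS)-2,5,5,8a-tetramethyl-3,4,4a,5,6,7,8,8a-octahydronaphthalen-1-yl]ethyl}-5-(4,4,5,5-tetramethyl-1,3,2-dioxaborolan-2-yl)penta-2,4-dienoate | CC1=C(CC/C(=C\C=C\B3OC(C)(C)C(C)(C)O3)C(=O)OCC)[C@@]2(C)CCCC(C)(C)[C@H]2CC1 | intermediate
12 | (2E,4E)-2-{2-[(4aR,8aS)-2,5,5,8a-tetramethyl-3,4,4a,5,6,7,8,8a-octahydronaphthalen-1-yl]ethyl}-5-(4,4,5,5-tetramethyl-1,3,2-dioxaborolan-2-yl)penta-2,4-dien-1-ol | CC1=C(CC/C(=C\C=C\B3OC(C)(C)C(C)(C)O3)CO)[C@@]2(C)CCCC(C)(C)[C@H]2CC1 | intermediate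
13 | 4-bromofuran-2(5H)-one | O=C1C=C(Br)CO1 | starting material
14 | 4-[(1E,3E)-4-(hydroxymethyl)-6-[(4aR,8aS)-2,5,5,8a-tetramethyl-3,4,4a,5,6,7,8,8a-octahydronaphthalen-1-yl]hexa-1,3-dien-1-yl]furan-2(5H)-one | CC1=C(CC/C(=C\C=C\C2=CC(=O)OC2)CO)[C@@]2(C)CCCC(C)(C)[C@H]2CC1 | target

**Totals**
Total step count: 7. Longest linear sequence: 7 steps (1 → 14); all other inputs are purchased.

**Three steps most likely to fail**

Step 3 (bicyclization). The risks are these:
- The alkene-terminated, Z-configured substrate lies outside the proven scope of the chiral acid, so the enantiomer ratio and the cis/trans ring-fusion ratio are uncertain.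
- The cascade may stop after one ring.
- Loss of a proton from C-3 or from the 2-methyl group would give alkene regioisomers, especially from the 3Z part of 4.
- 5 is an oil, so the enantiomeric excess of this step is the enantiomeric excess of the target.

The fallback uses a carboxyl-terminated cyclization, which has far better asymmetric precedent, and sets out from 1:
- Wittig reaction of 1 with the ylide from (2-carboxyethyl)triphenylphosphonium bromide (NaHMDS, THF) gives (7Z)-4,8,12-trimethyltrideca-3,7,11-trienoic acid F1; its 3E/3Z ratio is immaterial.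
- Bicyclization with the chiral acid, now terminated by the carboxyl group, gives the cis-A/B-fused γ-lactone 3a,6,6,9a-tetramethyldecahydronaphtho[2,1-b]furan-2(1H)-one F2.
- LiAlH4 in THF gives the diol 1-(2-hydroxyethyl)-2,5,5,8a-tetramethyldecahydronaphthalen-2-ol F3.
- PPh3/I2 in CH2Cl2 converts the primary alcohol into the iodide and dehydrates the tertiary alcohol towards the tetrasubstituted position, giving (4aR,8aS)-1-(2-iodoethyl)-2,5,5,8a-tetramethyl-3,4,4a,5,6,7,8,8a-octahydronaphthalene F4.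
- F4 alkylates carbanion 7 as in step 4 and the route is rejoined at 8.

Step 5 (HWE). The E/Z ratio of the trisubstituted alkene may be only moderate, and the boryl enal may suffer conjugate addition or boronate complexation by the basic carbanion. The fallback fixes the geometry by a cross-coupling instead and sets out from 5 and 9:
- Zinc insertion into 5 (Zn dust, cat. I2, DMA, 70 °C) gives {2-[(4aR,8aS)-2,5,5,8a-tetramethyl-3,4,4a,5,6,7,8,8a-octahydronaphthalen-1-yl]ethyl}zinc bromide F5.
- Wittig reaction of 9 with ethyl bromo(triphenylphosphoranylidene)acetate (CH2Cl2, rt) gives ethyl (2Z,4E)-2-bromo-5-(4,4,5,5-tetramethyl-1,3,2-dioxaborolan-2-yl)penta-2,4-dienoate F6, with bromine cis to the vinyl chain.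
- Negishi coupling of F5 with F6 (Pd(dppf)Cl2, THF/DMA, rt) replaces bromine by the alkyl chain with retention and rejoins the route at 11.

Step 7 (Suzuki). The bromobutenolide and the triene-butenolide product are base- and light-sensitive, and the dienylboronate can protodeboronate. The fallback forms the last C–C bond by a Heck reaction without any organometallic and sets out from 8:
- HWE reaction of 8 (through 10) with acrolein gives ethyl (2E)-2-{2-[(4aR,8aS)-2,5,5,8a-tetramethyl-3,4,4a,5,6,7,8,8a-octahydronaphthalen-1-yl]ethyl}penta-2,4-dienoate F7.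
- DIBAL-H at −78 °C gives (2E)-2-{2-[(4aR,8aS)-2,5,5,8a-tetramethyl-3,4,4a,5,6,7,8,8a-octahydronaphthalen-1-yl]ethyl}penta-2,4-dien-1-ol F8.
- Heck vinylation of the terminal diene carbon of F8 with 13 (Pd(OAc)2, Bu4NCl, NaHCO3, DMF, 50 °C) gives the 1E alkene by syn β-hydride elimination and arrives directly at 14.

**Further compounds**
F1 | step 3 | (7Z)-4,8,12-trimethyltrideca-3,7,11-trienoic acid (3E/3Z mixture) | OC(=O)CC=C(C)CC/C=C(/C)CCC=C(C)C
F2 | step 3 | cis-A/B-fused 3a,6,6,9a-tetramethyldecahydronaphtho[2,1-b]furan-2(1H)-one (ring-fusion carbons as C-4a/C-8a of 5; epimer mixture at C-3a/C-9b) | CC12OC(=O)CC1[C@@]1(C)CCCC(C)(C)[C@H]1CC2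
F3 | step 3 | 1-(2-hydroxyethyl)-2,5,5,8a-tetramethyldecahydronaphthalen-2-ol (ring-fusion carbons as in 5; epimer mixture at C-1/C-2) | CC1(O)C(CCO)[C@@]2(C)CCCC(C)(C)[C@H]2CC1
F4 | step 3 | (4aR,8aS)-1-(2-iodoethyl)-2,5,5,8a-tetramethyl-3,4,4a,5,6,7,8,8a-octahydronaphthalene | CC1=C(CCI)[C@@]2(C)CCCC(C)(C)[C@H]2CC1
F5 | step 5 | {2-[(4aR,8aS)-2,5,5,8a-tetramethyl-3,4,4a,5,6,7,8,8a-octahydronaphthalen-1-yl]ethyl}zinc bromide | CC1=C(CC[Zn]Br)[C@@]2(C)CCCC(C)(C)[C@H]2CC1
F6 | step 5 | ethyl (2Z,4E)-2-bromo-5-(4,4,5,5-tetramethyl-1,3,2-dioxaborolan-2-yl)penta-2,4-dienoate | CCOC(=O)/C(Br)=C/C=C/B1OC(C)(C)C(C)(C)O1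
F7 | step 7 | ethyl (2E)-2-{2-[(4aR,8aS)-2,5,5,8a-tetramethyl-3,4,4a,5,6,7,8,8a-octahydronaphthalen-1-yl]ethyl}penta-2,4-dienoate | CC1=C(CC/C(=C\C=C)C(=O)OCC)[C@@]2(C)CCCC(C)(C)[C@H]2CC1
F8 | step 7 | (2E)-2-{2-[(4aR,8aS)-2,5,5,8a-tetramethyl-3,4,4a,5,6,7,8,8a-octahydronaphthalen-1-yl]ethyl}penta-2,4-dien-1-ol | CC1=C(CC/C(=C\C=C)CO)[C@@]2(C)CCCC(C)(C)[C@H]2CC1
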